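**Retrosynthetic overview**
Wailupemycin H (22) is cut at both pyrone-C3–CH2 bonds of the methylene bridge (Mannich/Michael logic) into tetralone monomer 18 and naphthyl pyrone 19; 19 is dehydrated, aromatised 18, so one monomer synthesis feeds both halves.
The carbocyclic ring of 18 is opened at C1–C2 and C3–C4 together: Michael–Claisen annulation of the benzylic anion of aryl ester 8 with chiral dioxinone 12, whose C5=C6 unit supplies C2 and C3, the C3 oxygen and a temporary C2 carboxyl held in the dioxanone ring.
Enabling feature: in the tetralone ring the C1 carbonyl (on C8a) and the C4 methine (on C4a) are ortho on the benzene ring, C4–H lies between that ring and C6 of the 2-pyrone (doubly stabilised carbanion), and the C3 oxygen is β to the C1 ketone (maps onto a β-oxy-acrylate acceptor).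
Ring order: pyrone and benzene rings are bought; temporary dioxanone ring (steps 4–5); carbocyclic tetralone ring (step 6); naphthalene ring by dehydration (step 9); methylene bridge last (steps 10–11).
Ester 8 comes from a Negishi union of pyrone 2 with bromo ester 5; dioxinone 12 comes from (S)-3-hydroxy-3-phenylpropanoic acid, whose stereocentre is relayed through the tert-butyl acetal carbon to C3.

Key step: step 6

Remark on the chemistry: 15 and 16 are drawn as chelated enols; the configuration at C2 of the tetralone is immaterial because this carbon ends as CH2. Compound 18 is divided between step 9 and step 11.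

**Step 1**
Reactants: 1 4-hydroxy-6-methyl-2H-pyran-2-one
Product: 2 4-(benzyloxy)-6-methyl-2H-pyran-2-one
Conditions: BnBr, K2CO3, DMF, 50 °C
Reagents that add atoms: benzyl bromide, BrCc1ccccc1
Why: Williamson-type O-alkylation of the vinylogous acid, where the potassium pyronate in DMF should react mainly at the 4-oxygen; the benzyl ether withstands the later amide bases and is removed by hydrogenolysis.

**Step 2**
Reactants: 3 1-(benzyloxy)-3-bromobenzene
Product: 5 phenyl 2-(benzyloxy)-6-bromobenzoate, via aryllithium 4 (not isolated)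
Conditions: LiN(i-Pr)2, THF, −78 °C; then transfer into PhOCOCl, THF, −78 °C
Reagents that add atoms: phenyl chloroformate, O=C(Cl)Oc1ccccc1
Why: Directed ortho-lithiation at the position flanked by bromine and the ether oxygen, then acylation by inverse addition to the chloroformate, should install the hindered phenyl ester directly; −78 °C is held to prevent loss of LiBr to the aryne.

**Step 3**
Reactants: 2 4-(benzyloxy)-6-methyl-2H-pyran-2-one, 5 phenyl 2-(benzyloxy)-6-bromobenzoate
Product: 8 phenyl 2-(benzyloxy)-6-{[4-(benzyloxy)-2-oxo-2H-pyran-6-yl]methyl}benzoate, via lithiated pyrone 6 (not isolated), via zinc reagent 7 (not isolated)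
Conditions: 2, LiN(SiMe3)2, THF, −78 °C; ZnCl2, −78 → 0 °C; then 5, Pd(OAc)2 (3 mol%), SPhos (6 mol%), THF, 25 → 50 °C
Reagents that add atoms: none
Why: Lateral deprotonation of the 6-methyl group (vinylogous enolate), transmetalation to zinc and Negishi cross-coupling with the aryl bromide should form the aryl–CH2 bond; the weakly basic zinc reagent tolerates the phenyl ester and the pyrone lactone.

**Step 4**
Reactants: 9 (S)-3-hydroxy-3-phenylpropanoic acid
Product: 10 (2R,6S)-2-tert-butyl-6-phenyl-1,3-dioxan-4-one
Conditions: t-BuCHO, pyridinium p-toluenesulfonate (cat.), CH2Cl2, reflux, azeotropic removal of water; recrystallisation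
Reagents that add atoms: pivalaldehyde, CC(C)(C)C=O
Why: Acid-catalysed acetalisation of the β-hydroxy acid under thermodynamic control should give the cis-dioxanone with both substituents equatorial, so the carbinol centre of the acid sets the new acetal centre as R.

**Step 5**
Reactants: 10 (2R,6S)-2-tert-butyl-6-phenyl-1,3-dioxan-4-one
Product: 12 (R)-2-tert-butyl-6-phenyl-4H-1,3-dioxin-4-one, via bromo dioxanone 11 (not isolated)
Conditions: N-bromosuccinimide (1.05 equiv), AIBN (cat.), PhCF3, 80 °C; then Et3N, 0 → 25 °C
Reagents that add atoms: none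
Why: Radical bromination at the benzylic, α-oxygenated C6–H followed by dehydrobromination of the tertiary α-bromo ether should introduce the C5=C6 double bond; the C6 centre is destroyed while the acetal centre keeps the stereochemical information.

**Step 6**
Reactants: 8 phenyl 2-(benzyloxy)-6-{[4-(benzyloxy)-2-oxo-2H-pyran-6-yl]methyl}benzoate, 12 (R)-2-tert-butyl-6-phenyl-4H-1,3-dioxin-4-one
Product: 15 (2R,10R,10aR)-6-(benzyloxy)-10-[4-(benzyloxy)-2-oxo-2H-pyran-6-yl]-2-tert-butyl-5-hydroxy-10a-phenyl-10,10a-dihydro-4H-naphtho[2,3-d][1,3]dioxin-4-one (enol form of the dioxanone-fused tetralone), via benzylic lithium anion 13 (not isolated), via Michael adduct enolate 14 (not isolated)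
Conditions: 8, LiN(SiMe3)2 (1.05 equiv), THF/DMPU, −78 °C; 12 (1.2 equiv), −78 °C, then −78 → −45 °C; AcOH, −78 °C
Reagents that add atoms: none
Why: Proposed new method: deprotonation of the doubly activated ArCH2–pyrone methylene gives a delocalised lithium anion (an ortho-quinodimethide ester dienolate) that should add in Michael fashion to C6 of the 6-phenyl dioxinone, after which the lactone enolate should acylate itself on the neighbouring phenyl ester (Claisen/Dieckmann step, loss of phenoxide), so the benzylic C–C bond and the acyl–CH bond of the tetralone ring form in one flask; the closest known reactions are the Michael–Claisen (Staunton–Weinreb) annulation of laterally lithiated ortho-toluate esters with enones and 4-alkoxypyranones and the conjugate addition of cuprates to 2-tert-butyl-6-alkyl-dioxinones, but a 6-aryl dioxinone has not served as acceptor for a stabilised benzylic lithium or for building a fully substituted carbinol carbon in this way. The only ring closed is the carbocyclic ring of the tetralone, by a 6-(enolexo)-exo-trig acylation after the intermolecular Michael step. The carbinol centre (tetralone C3) is controlled by the acetal carbon: the nucleophile should enter the dioxinone face anti to tert-butyl (axial attack on the sofa conformer), which with the R acetal places oxygen and phenyl as in the target. The methine centre (tetralone C4) should follow from a closed, lithium-bridged endo transition state in which pyronyl takes the outside position of the E-configured dienolate and the enolate oxygen is tied to the dioxinone carbonyl, putting pyronyl cis to the acetal oxygen and trans to phenyl. The step needs 1,4- over 1,2-addition (soft delocalised anion, hindered acylal carbonyl), Claisen closure faster than β-elimination of the acetal oxygen (activated phenyl ester, temperature below −40 °C, cold acidic quench) and no self-condensation of the anion (2,6-disubstituted ester).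

**Step 7**
Reactants: 15 enolised dioxanone-fused tetralone
Product: 17 (3R,4S)-8-(benzyloxy)-4-[4-(benzyloxy)-2-oxo-2H-pyran-6-yl]-3-hydroxy-3-phenyl-3,4-dihydronaphthalen-1(2H)-one, via keto acid 16 (not isolated)
Conditions: AcOH/THF/H2O (3:1:1), 45 °C
Reagents that add atoms: none
Why: Mild acid hydrolysis of the acylal (carboxylate leaving group) should release pivalaldehyde and the β-keto acid, which decarboxylates at this temperature to leave C2 as CH2 and the tertiary alcohol free; the C3–O bond is not broken, so both stereocentres are kept.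

**Step 8**
Reactants: 17 (3R,4S)-8-(benzyloxy)-4-[4-(benzyloxy)-2-oxo-2H-pyran-6-yl]-3-hydroxy-3-phenyl-3,4-dihydronaphthalen-1(2H)-one
Product: 18 (3R,4S)-3,8-dihydroxy-4-(4-hydroxy-2-oxo-2H-pyran-6-yl)-3-phenyl-3,4-dihydronaphthalen-1(2H)-one
Conditions: H2 (1 atm), Pd/C (10% palladium on carbon), EtOAc, 25 °C
Reagents that add atoms: none
Why: Hydrogenolysis of both benzyl ethers under neutral conditions; the tertiary benzylic alcohol, the aryl ketone and the pyrone should survive short exposure without acid.

**Step 9**
Reactants: 18 (3R,4S)-3,8-dihydroxy-4-(4-hydroxy-2-oxo-2H-pyran-6-yl)-3-phenyl-3,4-dihydronaphthalen-1(2H)-one (one portion)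
Product: 19 6-(4,5-dihydroxy-2-phenylnaphthalen-1-yl)-4-hydroxy-2H-pyran-2-one
Conditions: TsOH·H2O (10 mol%), 1,4-dioxane, 60 °C
Reagents that add atoms: none
Why: Acid-catalysed E1 dehydration of the β-hydroxy ketone through the tertiary benzylic cation, then tautomerisation to the naphthol, is driven by aromatisation; both stereocentres are erased, so stereochemically impure fractions of 18 can also be used here.

**Step 10**
Reactants: 19 6-(4,5-dihydroxy-2-phenylnaphthalen-1-yl)-4-hydroxy-2H-pyran-2-one
Product: 20 3-[(dimethylamino)methyl]-6-(4,5-dihydroxy-2-phenylnaphthalen-1-yl)-4-hydroxy-2H-pyran-2-one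
Conditions: Me2N=CH2+ I− (1.0 equiv), MeCN, 0 → 25 °C; neutralisation with NaHCO3 (1 equiv)
Reagents that add atoms: dimethyl(methylidene)ammonium iodide, C=[N+](C)C.[I-]
Why: Mannich reaction at C3 of the 4-hydroxy-2-pyrone, the most nucleophilic (enolic, 1,3-dioxygenated) carbon of 19, which should react with the preformed iminium salt without base while the neutral naphthalenediol ring stays untouched.

**Step 11**
Reactants: 20 3-[(dimethylamino)methyl]-6-(4,5-dihydroxy-2-phenylnaphthalen-1-yl)-4-hydroxy-2H-pyran-2-one, 18 (3R,4S)-3,8-dihydroxy-4-(4-hydroxy-2-oxo-2H-pyran-6-yl)-3-phenyl-3,4-dihydronaphthalen-1(2H)-one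
Product: 22 wailupemycin H, via methylidene dione 21 (not isolated)
Conditions: 18 (1.1 equiv), MeCN, 60 °C, N2 stream
Reagents that add atoms: none
Why: Thermal retro-Mannich loss of dimethylamine from the zwitterionic Mannich base should give the 3-methylidene-pyran-2,4-dione, which is trapped by Michael addition of pyrone C3 of 18 (the reaction type that forms methylene-bis(4-hydroxycoumarins)); no stereocentre is touched.

**Compound list**
1 | 4-hydroxy-6-methyl-2H-pyran-2-one | Cc1cc(O)cc(=O)o1 | starting material
2 | 4-(benzyloxy)-6-methyl-2H-pyran-2-one | Cc1cc(OCc2ccccc2)cc(=O)o1 | intermediate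
3 | 1-(benzyloxy)-3-bromobenzene | Brc1cccc(OCc2ccccc2)c1 | starting material
4 | 2-(benzyloxy)-6-bromophenyllithium | [Li]c1c(Br)cccc1OCc1ccccc1 | intermediate
5 | phenyl 2-(benzyloxy)-6-bromobenzoate | O=C(Oc1ccccc1)c1c(Br)cccc1OCc1ccccc1 | intermediate
6 | 4-(benzyloxy)-6-(lithiomethyl)-2H-pyran-2-one | [Li]Cc1cc(OCc2ccccc2)cc(=O)o1 | intermediate
7 | {[4-(benzyloxy)-2-oxo-2H-pyran-6-yl]methyl}zinc chloride | Cl[Zn]Cc1cc(OCc2ccccc2)cc(=O)o1 | intermediate
8 | phenyl 2-(benzyloxy)-6-{[4-(benzyloxy)-2-oxo-2H-pyran-6-yl]methyl}benzoate | O=C(Oc1ccccc1)c1c(Cc2cc(OCc3ccccc3)cc(=O)o2)cccc1OCc1ccccc1 | intermediate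
9 | (S)-3-hydroxy-3-phenylpropanoic acid | OC(=O)C[C@H](O)c1ccccc1 | starting material
10 | (2R,6S)-2-tert-butyl-6-phenyl-1,3-dioxan-4-one (cis) | CC(C)(C)[C@H]1OC(=O)C[C@@H](c2ccccc2)O1 | intermediate
11 | (2S)-6-bromo-2-tert-butyl-6-phenyl-1,3-dioxan-4-one (C6 epimers) | CC(C)(C)[C@H]1OC(=O)CC(Br)(c2ccccc2)O1 | intermediate
12 | (R)-2-tert-butyl-6-phenyl-4H-1,3-dioxin-4-one | CC(C)(C)[C@H]1OC(=O)C=C(c2ccccc2)O1 | intermediate
13 | benzylic lithium anion of 8 (lithiated at the ArCH2 carbon) | O=C(Oc1ccccc1)c1c(C([Li])c2cc(OCc3ccccc3)cc(=O)o2)cccc1OCc1ccccc1 | intermediate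
14 | Michael adduct, lithium enolate of the 6,6-disubstituted dioxanone (new C–C bond trans to tert-butyl) | CC(C)(C)[C@H]1OC(O[Li])=C[C@](c2ccccc2)([C@@H](c2cc(OCc3ccccc3)cc(=O)o2)c2cccc(OCc3ccccc3)c2C(=O)Oc2ccccc2)O1 | intermediate
15 | (2R,10R,10aR)-6-(benzyloxy)-10-[4-(benzyloxy)-2-oxo-2H-pyran-6-yl]-2-tert-butyl-5-hydroxy-10a-phenyl-10,10a-dihydro-4H-naphtho[2,3-d][1,3]dioxin-4-one | OC1=C2C(=O)O[C@H](C(C)(C)C)O[C@@]2(c3ccccc3)[C@@H](c3cc(OCc4ccccc4)cc(=O)o3)c3cccc(OCc4ccccc4)c13 | intermediate
16 | (3R,4S)-8-(benzyloxy)-4-[4-(benzyloxy)-2-oxo-2H-pyran-6-yl]-1,3-dihydroxy-3-phenyl-3,4-dihydronaphthalene-2-carboxylic acid (enol form of the β-keto acid) | OC1=C(C(=O)O)[C@](O)(c2ccccc2)[C@@H](c2cc(OCc3ccccc3)cc(=O)o2)c2cccc(OCc3ccccc3)c12 | intermediate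
17 | (3R,4S)-8-(benzyloxy)-4-[4-(benzyloxy)-2-oxo-2H-pyran-6-yl]-3-hydroxy-3-phenyl-3,4-dihydronaphthalen-1(2H)-one | O=C1C[C@](O)(c2ccccc2)[C@@H](c2cc(OCc3ccccc3)cc(=O)o2)c2cccc(OCc3ccccc3)c21 | intermediate
18 | (3R,4S)-3,8-dihydroxy-4-(4-hydroxy-2-oxo-2H-pyran-6-yl)-3-phenyl-3,4-dihydronaphthalen-1(2H)-one | O=C1C[C@](O)(c2ccccc2)[C@@H](c2cc(O)cc(=O)o2)c2cccc(O)c21 | intermediate
19 | 6-(4,5-dihydroxy-2-phenylnaphthalen-1-yl)-4-hydroxy-2H-pyran-2-one | O=c1cc(O)cc(-c2c(-c3ccccc3)cc(O)c3c(O)cccc23)o1 | intermediate
20 | 3-[(dimethylamino)methyl]-6-(4,5-dihydroxy-2-phenylnaphthalen-1-yl)-4-hydroxy-2H-pyran-2-one | CN(C)Cc1c(O)cc(-c2c(-c3ccccc3)cc(O)c3c(O)cccc23)oc1=O | intermediate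
21 | 6-(4,5-dihydroxy-2-phenylnaphthalen-1-yl)-3-methylidene-2H-pyran-2,4(3H)-dione | C=C1C(=O)C=C(-c2c(-c3ccccc3)cc(O)c3c(O)cccc23)OC1=O | intermediate
22 | wailupemycin H | O=C1C[C@](O)(c2ccccc2)[C@@H](c2cc(O)c(Cc3c(O)cc(-c4c(-c5ccccc5)cc(O)c5c(O)cccc45)oc3=O)c(=O)o2)c2cccc(O)c21 | target

**Step count**
Total: 11 steps. Longest linear sequence: 8 steps (for example steps 2, 3, 6, 7, 8, 9, 10, 11 from 3).

**Steps most likely to fail**

Step 6 (Proposed new method). The stabilised anion may add too slowly or reversibly to the hindered, electron-rich β-carbon. The intermediate enolate may lose the acetal oxygen by β-elimination (ring opening, then aromatisation) faster than the Claisen closure. Facial or endo/exo selectivity may be incomplete. The fallback uses known chemistry, sets out from 8 and returns to the route at 17. Crossed Claisen condensation of 8 with excess lithium enolate of acetophenone (THF, −78 °C) should give the 1,3-diketone 1-[2-(benzyloxy)-6-{[4-(benzyloxy)-2-oxo-2H-pyran-6-yl]methyl}phenyl]-3-phenylpropane-1,3-dione F1. Base-mediated intramolecular aldol addition of the doubly activated methylene of F1 to the benzoyl carbonyl (Cs2CO3, MeOH, 25 °C, 6-(enolexo)-exo-trig) should then give 17 as a racemate, that is, together with its mirror image (3S,4R)-8-(benzyloxy)-4-[4-(benzyloxy)-2-oxo-2H-pyran-6-yl]-3-hydroxy-3-phenyl-3,4-dihydronaphthalen-1(2H)-one F2. Diastereoselection at C4 would have to be optimised, and 17 would be separated from F2 by preparative HPLC on a chiral stationary phase before continuing with step 8.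

Step 7. Acid may ionise the tertiary benzylic C3–O bond (dehydration and aromatisation to the naphthol), or the β-hydroxy ketone may open by retro-aldol cleavage during hydrolysis. The fallback sets out from 15 and returns at 17. Acid-free thermolysis in wet 1,4-dioxane at 90 °C should extrude pivalaldehyde from the enolised 5-acyl-dioxanone, as 5-acyl-2,2-dimethyl-1,3-dioxane-4,6-diones do on heating. This would give the α-oxoketene (3R,4S)-8-(benzyloxy)-4-[4-(benzyloxy)-2-oxo-2H-pyran-6-yl]-3-hydroxy-2-(oxomethylidene)-3-phenyl-3,4-dihydronaphthalen-1(2H)-one F3, which is hydrated in situ to keto acid 16 and decarboxylates to 17.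

Step 11. The bridge may scramble by reversible retro-Michael cleavage into symmetrical dimers, the naphthalenediol ring may compete as a carbon nucleophile, or the liberated amine may induce dehydration of the β-hydroxy ketone. The fallback sets out from 19 (with 18), bypasses 20 and returns at 22. Direct three-component coupling with aqueous formaldehyde (1 equiv) in EtOH/phosphate buffer (pH 7) at 25 °C should hydroxymethylate 19 at pyrone C3 to 6-(4,5-dihydroxy-2-phenylnaphthalen-1-yl)-4-hydroxy-3-(hydroxymethyl)-2H-pyran-2-one F4. F4 loses water to 21, which is trapped by 18 (Knoevenagel–Michael sequence). The cross-coupled 22 would be separated from symmetrical coupling products by reversed-phase HPLC.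

**Further compounds**
F1 | step 6 | 1-[2-(benzyloxy)-6-{[4-(benzyloxy)-2-oxo-2H-pyran-6-yl]methyl}phenyl]-3-phenylpropane-1,3-dione | O=C(CC(=O)c1ccccc1)c1c(Cc2cc(OCc3ccccc3)cc(=O)o2)cccc1OCc1ccccc1
F2 | step 6 | (3S,4R)-8-(benzyloxy)-4-[4-(benzyloxy)-2-oxo-2H-pyran-6-yl]-3-hydroxy-3-phenyl-3,4-dihydronaphthalen-1(2H)-one | O=C1C[C@@](O)(c2ccccc2)[C@H](c2cc(OCc3ccccc3)cc(=O)o2)c2cccc(OCc3ccccc3)c21
F3 | step 7 | (3R,4S)-8-(benzyloxy)-4-[4-(benzyloxy)-2-oxo-2H-pyran-6-yl]-3-hydroxy-2-(oxomethylidene)-3-phenyl-3,4-dihydronaphthalen-1(2H)-one | O=C1C(=C=O)[C@](O)(c2ccccc2)[C@@H](c2cc(OCc3ccccc3)cc(=O)o2)c2cccc(OCc3ccccc3)c21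
F4 | step 11 | 6-(4,5-dihydroxy-2-phenylnaphthalen-1-yl)-4-hydroxy-3-(hydroxymethyl)-2H-pyran-2-one | OCc1c(O)cc(-c2c(-c3ccccc3)cc(O)c3c(O)cccc23)oc1=O
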